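**Retrosynthetic overview**

1. Target acid ⇐ methyl ester ⇐ double Wittig methylenation of a dioxane-bearing cis-decalin-2,7-dione.
2. 1,2-Dioxane (last ring formed) ⇐ cobalt-catalysed hydroperoxysilylation of the side-chain trisubstituted alkene, then intramolecular peroxy-Michael addition to the (E)-2-methyl enoate.
3. cis-Decalindione ⇐ key step: a Birch-derived 1-methoxycyclohexa-1,4-diene (ring A, its two halves still equivalent) is unmasked and taken in one pot through amine-catalysed enantioselective olefin isomerisation and intramolecular Michael addition of a tethered methyl ketone (closes ring B, sets C4a and C8a).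
4. Cyclisation precursor ⇐ methyl ketone ⇐ thioester ⇐ Evans alkylation (sets C6) of the dihydroanisole acyl oxazolidinone with a C10 allylic halide made from geranyl chloride.
5. Dihydroanisole acid ⇐ Birch reduction of 3-(4-methoxyphenyl)-3-methylbutanoic acid ⇐ anisole + 3-methylbut-2-enoic acid. Ring order: A, then B, then the dioxane.

The pseudo-enantiomer of the cinchona amine that delivers the (S) γ-stereocentre in step 9 is assigned by a test reaction.

Locants used for the decalin: C1–C4 and C4a/C8a are ring A, C5–C8 are ring B; C2 and C7 carry the oxygen (later methylidene) functions, C5 is CMe2, C6 carries the side chain.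

**Route**

Step 1
Reactants: 1 anisole; 2 3-methylbut-2-enoic acid
Product: 3 3-(4-methoxyphenyl)-3-methylbutanoic acid
Conditions: TfOH (10 mol%), anisole (4 equiv, neat), 50 °C
Reagents that add atoms: none
Why: Acid-catalysed Friedel–Crafts hydroarylation: protonation of 2 gives the tertiary cation, which alkylates anisole para to the methoxy group and so joins the quaternary CMe2 carbon (future C5) to ring A; no stereocentre is formed.

Step 2
Reactants: 3 3-(4-methoxyphenyl)-3-methylbutanoic acid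
Product: 4 3-(4-methoxycyclohexa-1,4-dien-1-yl)-3-methylbutanoic acid
Conditions: Li, NH3(l), THF, t-BuOH, −78 → −33 °C; NH4Cl; cold pH 6 work-up, used at once
Reagents that add atoms: none
Why: Birch reduction of a 4-alkylanisole gives the 1-methoxy-1,4-diene (the carboxylate is inert), which stores ring A as a base-stable latent cyclohex-3-enone whose two halves are still equivalent; no stereocentre is formed.

Step 3
Reactants: 4 3-(4-methoxycyclohexa-1,4-dien-1-yl)-3-methylbutanoic acid; 5 (4S)-4-benzyl-1,3-oxazolidin-2-one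
Product: 7 (4S)-4-benzyl-3-[3-(4-methoxycyclohexa-1,4-dien-1-yl)-3-methylbutanoyl]-1,3-oxazolidin-2-one, via mixed pivalic anhydride 6 (not isolated)
Conditions: t-BuCOCl, Et3N, THF, −20 °C; then 5, LiCl, −20 °C → rt
Reagents that add atoms: none
Why: N-Acylation of the Evans oxazolidinone through the mixed pivalic anhydride under basic conditions that leave the acid-labile enol ether intact; the auxiliary stereocentre is not touched.

Step 4
Reactants: 8 geranyl chloride [(2E)-1-chloro-3,7-dimethylocta-2,6-diene]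
Product: 9 (4E)-6-chloro-4-methylhex-4-enal
Conditions: O3 (1.0 equiv), pyridine (3 equiv), CH2Cl2, −78 °C
Reagents that add atoms: ozone, [O-][O+]=O
Why: Chemoselective ozonolysis of the electron-rich terminal alkene (the 2,3-alkene is deactivated by the allylic chloride), with pyridine converting the carbonyl oxide directly into the aldehyde; the (E)-alkene is retained.

Step 5
Reactants: 9 (4E)-6-chloro-4-methylhex-4-enal; 10 methyl 2-(triphenyl-λ5-phosphanylidene)propanoate
Product: 11 methyl (2E,6E)-8-chloro-2,6-dimethylocta-2,6-dienoate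
Conditions: CH2Cl2, rt
Reagents that add atoms: none
Why: Wittig olefination with a stabilised ylide gives the (E)-2-methyl enoate under thermodynamic control and does not touch the allylic chloride; no stereocentre is formed.

Step 6
Reactants: 7 (4S)-4-benzyl-3-[3-(4-methoxycyclohexa-1,4-dien-1-yl)-3-methylbutanoyl]-1,3-oxazolidin-2-one; 11 methyl (2E,6E)-8-chloro-2,6-dimethylocta-2,6-dienoate
Product: 14 methyl (2E,6E,9S)-10-[(4S)-4-benzyl-2-oxo-1,3-oxazolidin-3-yl]-9-[2-(4-methoxycyclohexa-1,4-dien-1-yl)propan-2-yl]-2,6-dimethyl-10-oxodeca-2,6-dienoate, via allylic iodide 12 (not isolated), via sodium enolate 13 (not isolated)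
Conditions: 11, NaI, THF, rt; 7, NaN(SiMe3)2, THF, −78 °C; combine, −78 → −40 °C
Reagents that add atoms: none
Why: Evans asymmetric alkylation: the chelated (Z)-sodium enolate is attacked by the Finkelstein-activated allylic iodide on the face opposite the benzyl group, which sets C9 (the future ring carbon C6) as S and attaches the whole side chain.

Step 7
Reactants: 14 methyl (2E,6E,9S)-10-[(4S)-4-benzyl-2-oxo-1,3-oxazolidin-3-yl]-9-[2-(4-methoxycyclohexa-1,4-dien-1-yl)propan-2-yl]-2,6-dimethyl-10-oxodeca-2,6-dienoate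
Product: 15 methyl (2E,6E,9S)-10-(ethylsulfanyl)-9-[2-(4-methoxycyclohexa-1,4-dien-1-yl)propan-2-yl]-2,6-dimethyl-10-oxodeca-2,6-dienoate
Conditions: EtSH, n-BuLi, THF, 0 °C; aq. NH4Cl
Reagents that add atoms: ethanethiol, CCS
Why: Thiolate cleavage of the N-acyl oxazolidinone at the exocyclic carbonyl (transthioesterification) is non-epimerising, spares the methyl ester and returns the auxiliary.

Step 8
Reactants: 15 methyl (2E,6E,9S)-10-(ethylsulfanyl)-9-[2-(4-methoxycyclohexa-1,4-dien-1-yl)propan-2-yl]-2,6-dimethyl-10-oxodeca-2,6-dienoate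
Product: 16 methyl (2E,6E,9S)-9-[2-(4-methoxycyclohexa-1,4-dien-1-yl)propan-2-yl]-2,6-dimethyl-10-oxoundeca-2,6-dienoate
Conditions: Me2CuLi (from MeLi and CuI), Et2O, −78 °C; aq. NH4Cl
Reagents that add atoms: lithium dimethylcuprate, [Li+].C[Cu-]C
Why: Gilman cuprate coupling of a thioester stops at the methyl ketone at −78 °C, leaves the enoate and the enol ether alone and uses no base that could epimerise the α-stereocentre.

Step 9
Reactants: 16 methyl (2E,6E,9S)-9-[2-(4-methoxycyclohexa-1,4-dien-1-yl)propan-2-yl]-2,6-dimethyl-10-oxoundeca-2,6-dienoate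
Product: 19 methyl (2E,6E)-8-[(4aS,6S,8aS)-5,5-dimethyl-2,7-dioxodecahydronaphthalen-6-yl]-2,6-dimethylocta-2,6-dienoate, via cyclohex-3-enone 17 (not isolated), via cyclohex-2-enone 18 (not isolated)
Conditions: (CO2H)2, THF/H2O, 0 °C; extract; then 9-amino-9-deoxy-epi-quinidine or 9-amino-9-deoxy-epi-quinine (20 mol%; pseudo-enantiomer chosen for the 4aS configuration), 2-chlorobenzoic acid (40 mol%), toluene, 40 °C
Reagents that add atoms: water, O
Why: Proposed new method: mild acid hydrolysis unmasks the cyclohex-3-enone 17, the primary amine catalyst converts it into a dienamine that is protonated enantioselectively at the γ-carbon (sets C4a as S in 18), and the resulting iminium ion is trapped by the enol or enamine of the tethered methyl ketone in a 6-exo Michael addition whose short tether can only reach the face it already occupies (sets C8a, cis ring fusion), the hindered C6–H not being enolised by the weak acid cocatalyst; the closest known reactions are the cinchona-diamine-catalysed isomerisation of Birch-derived β,γ-unsaturated cyclohexenones to 4-substituted cyclohex-2-enones and primary-amine-catalysed intramolecular Michael additions of ketones to enones.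

Step 10
Reactants: 19 methyl (2E,6E)-8-[(4aS,6S,8aS)-5,5-dimethyl-2,7-dioxodecahydronaphthalen-6-yl]-2,6-dimethylocta-2,6-dienoate
Product: 20 methyl (2E)-8-[(4aS,6S,8aS)-5,5-dimethyl-2,7-dioxodecahydronaphthalen-6-yl]-2,6-dimethyl-6-[(triethylsilyl)peroxy]oct-2-enoate (1:1 epimers at the peroxide carbon)
Conditions: cobalt bis(2,2,6,6-tetramethylheptane-3,5-dionate) (10 mol%), O2 (1 atm), Et3SiH, ClCH2CH2Cl, rt
Reagents that add atoms: dioxygen, O=O; triethylsilane, CC[SiH](CC)CC
Why: Isayama–Mukaiyama hydroperoxysilylation: hydrogen-atom transfer from a cobalt hydride to the only electron-rich alkene gives the tertiary radical, which is trapped by O2 and silylated while the enoate and both ketones stay untouched; the peroxide-bearing carbon is created without facial bias (planar radical, remote stereocentres) and is carried on as a 1:1 pair of epimers.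

Step 11
Reactants: 20 methyl (2E)-8-[(4aS,6S,8aS)-5,5-dimethyl-2,7-dioxodecahydronaphthalen-6-yl]-2,6-dimethyl-6-[(triethylsilyl)peroxy]oct-2-enoate
Product: 22 methyl (2R)-2-[(3R,6S)-6-{2-[(4aS,6S,8aS)-5,5-dimethyl-2,7-dioxodecahydronaphthalen-6-yl]ethyl}-6-methyl-1,2-dioxan-3-yl]propanoate, via tertiary hydroperoxide 21 (not isolated)
Conditions: K2CO3 (cat.), MeOH, 0 °C; then Et2NH, CF3CH2OH, rt; preparative HPLC
Reagents that add atoms: none
Why: Methanolysis of the silyl peroxide frees the tertiary hydroperoxide, which closes the 1,2-dioxane by reversible intramolecular peroxy-Michael addition (6-exo) to the (E)-enoate, the propanoate arm taking the equatorial position at C3 and C2 of the propanoate being fixed on enolate protonation, and the (2R,3R,6S) diastereomer is separated by preparative HPLC from its C6, C3 and C2 epimers, those of the 6S series being recyclable by re-equilibration under the same base.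

Step 12
Reactants: 22 methyl (2R)-2-[(3R,6S)-6-{2-[(4aS,6S,8aS)-5,5-dimethyl-2,7-dioxodecahydronaphthalen-6-yl]ethyl}-6-methyl-1,2-dioxan-3-yl]propanoate
Product: 23 methyl (2R)-2-[(3R,6S)-6-{2-[(4aS,6R,8aS)-5,5-dimethyl-2,7-dimethylidenedecahydronaphthalen-6-yl]ethyl}-6-methyl-1,2-dioxan-3-yl]propanoate
Conditions: Ph3PCH3Br (excess), KOt-Bu (slightly less than the salt), THF, 0 → 40 °C
Reagents that add atoms: methyltriphenylphosphonium bromide, C[P+](c1ccccc1)(c1ccccc1)c1ccccc1.[Br-]
Why: Double Wittig methylenation with excess Ph3P=CH2; dialkyl peroxides and methyl esters are tolerated by phosphorus ylides, and the C6 stereocentre should survive because its α-hydrogen, flanked by the quaternary carbon, is removed far more slowly than the C8 and ring A α-hydrogens (the descriptor at C6 changes from S to R only through the priority change at C7).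

Step 13
Reactants: 23 methyl (2R)-2-[(3R,6S)-6-{2-[(4aS,6R,8aS)-5,5-dimethyl-2,7-dimethylidenedecahydronaphthalen-6-yl]ethyl}-6-methyl-1,2-dioxan-3-yl]propanoate
Product: 24 (2R)-2-[(3R,6S)-6-{2-[(4aS,6R,8aS)-5,5-dimethyl-2,7-dimethylidenedecahydronaphthalen-6-yl]ethyl}-6-methyl-1,2-dioxan-3-yl]propanoic acid (CNP0363961.1)
Conditions: LiOH, THF/H2O, 0 °C → rt; then 1 M HCl, 0 °C
Reagents that add atoms: lithium hydroxide, [Li+].[OH-]
Why: Saponification of the methyl ester with cold LiOH and careful acidification, conditions that leave the dioxane, both exocyclic alkenes and all six stereocentres untouched.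

**Compound list**

1 | anisole (methoxybenzene) | COc1ccccc1 | starting material
2 | 3-methylbut-2-enoic acid | CC(C)=CC(=O)O | starting material
3 | 3-(4-methoxyphenyl)-3-methylbutanoic acid | COc1ccc(cc1)C(C)(C)CC(=O)O | intermediate
4 | 3-(4-methoxycyclohexa-1,4-dien-1-yl)-3-methylbutanoic acid | COC1=CCC(=CC1)C(C)(C)CC(=O)O | intermediate
5 | (4S)-4-benzyl-1,3-oxazolidin-2-one | O=C1N[C@@H](Cc2ccccc2)CO1 | starting material
6 | 3-(4-methoxycyclohexa-1,4-dien-1-yl)-3-methylbutanoic pivalic anhydride | COC1=CCC(=CC1)C(C)(C)CC(=O)OC(=O)C(C)(C)C | intermediate (not isolated)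
7 | (4S)-4-benzyl-3-[3-(4-methoxycyclohexa-1,4-dien-1-yl)-3-methylbutanoyl]-1,3-oxazolidin-2-one | COC1=CCC(=CC1)C(C)(C)CC(=O)N1[C@@H](Cc2ccccc2)COC1=O | intermediate
8 | geranyl chloride, (2E)-1-chloro-3,7-dimethylocta-2,6-diene | ClC/C=C(\C)CCC=C(C)C | starting material
9 | (4E)-6-chloro-4-methylhex-4-enal | ClC/C=C(\C)CCC=O | intermediate
10 | methyl 2-(triphenyl-λ5-phosphanylidene)propanoate | COC(=O)C(C)=P(c1ccccc1)(c1ccccc1)c1ccccc1 | starting material
11 | methyl (2E,6E)-8-chloro-2,6-dimethylocta-2,6-dienoate | ClC/C=C(\C)CC/C=C(\C)C(=O)OC | intermediate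
12 | methyl (2E,6E)-8-iodo-2,6-dimethylocta-2,6-dienoate | IC/C=C(\C)CC/C=C(\C)C(=O)OC | intermediate (not isolated)
13 | sodium (Z)-enolate of 7, sodium (1Z)-1-[(4S)-4-benzyl-2-oxo-1,3-oxazolidin-3-yl]-3-(4-methoxycyclohexa-1,4-dien-1-yl)-3-methylbut-1-en-1-olate | [Na+].[O-]/C(=C\C(C)(C)C1=CCC(OC)=CC1)N1[C@@H](Cc2ccccc2)COC1=O | intermediate (not isolated)
14 | methyl (2E,6E,9S)-10-[(4S)-4-benzyl-2-oxo-1,3-oxazolidin-3-yl]-9-[2-(4-methoxycyclohexa-1,4-dien-1-yl)propan-2-yl]-2,6-dimethyl-10-oxodeca-2,6-dienoate | O=C(N1[C@@H](Cc2ccccc2)COC1=O)[C@@H](C/C=C(\C)CC/C=C(\C)C(=O)OC)C(C)(C)C1=CCC(OC)=CC1 | intermediate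
15 | methyl (2E,6E,9S)-10-(ethylsulfanyl)-9-[2-(4-methoxycyclohexa-1,4-dien-1-yl)propan-2-yl]-2,6-dimethyl-10-oxodeca-2,6-dienoate | CCSC(=O)[C@@H](C/C=C(\C)CC/C=C(\C)C(=O)OC)C(C)(C)C1=CCC(OC)=CC1 | intermediate
16 | methyl (2E,6E,9S)-9-[2-(4-methoxycyclohexa-1,4-dien-1-yl)propan-2-yl]-2,6-dimethyl-10-oxoundeca-2,6-dienoate | CC(=O)[C@@H](C/C=C(\C)CC/C=C(\C)C(=O)OC)C(C)(C)C1=CCC(OC)=CC1 | intermediate
17 | methyl (2E,6E,9S)-2,6-dimethyl-10-oxo-9-[2-(4-oxocyclohex-1-en-1-yl)propan-2-yl]undeca-2,6-dienoate | CC(=O)[C@@H](C/C=C(\C)CC/C=C(\C)C(=O)OC)C(C)(C)C1=CCC(=O)CC1 | intermediate (not isolated)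
18 | methyl (2E,6E,9S)-2,6-dimethyl-10-oxo-9-{2-[(1S)-4-oxocyclohex-2-en-1-yl]propan-2-yl}undeca-2,6-dienoate | CC(=O)[C@@H](C/C=C(\C)CC/C=C(\C)C(=O)OC)C(C)(C)[C@H]1CCC(=O)C=C1 | intermediate (not isolated)
19 | methyl (2E,6E)-8-[(4aS,6S,8aS)-5,5-dimethyl-2,7-dioxodecahydronaphthalen-6-yl]-2,6-dimethylocta-2,6-dienoate (cis-fused) | O=C1CC[C@H]2[C@@H](C1)CC(=O)[C@@H](C/C=C(\C)CC/C=C(\C)C(=O)OC)C2(C)C | intermediate
20 | methyl (2E)-8-[(4aS,6S,8aS)-5,5-dimethyl-2,7-dioxodecahydronaphthalen-6-yl]-2,6-dimethyl-6-[(triethylsilyl)peroxy]oct-2-enoate, both epimers at chain C6 | O=C1CC[C@H]2[C@@H](C1)CC(=O)[C@@H](CCC(C)(OO[Si](CC)(CC)CC)CC/C=C(\C)C(=O)OC)C2(C)C | intermediate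
21 | methyl (2E)-8-[(4aS,6S,8aS)-5,5-dimethyl-2,7-dioxodecahydronaphthalen-6-yl]-6-hydroperoxy-2,6-dimethyloct-2-enoate, both epimers at chain C6 | O=C1CC[C@H]2[C@@H](C1)CC(=O)[C@@H](CCC(C)(OO)CC/C=C(\C)C(=O)OC)C2(C)C | intermediate (not isolated)
22 | methyl (2R)-2-[(3R,6S)-6-{2-[(4aS,6S,8aS)-5,5-dimethyl-2,7-dioxodecahydronaphthalen-6-yl]ethyl}-6-methyl-1,2-dioxan-3-yl]propanoate | O=C1CC[C@H]2[C@@H](C1)CC(=O)[C@@H](CC[C@@]1(C)CC[C@H]([C@@H](C)C(=O)OC)OO1)C2(C)C | intermediate
23 | methyl (2R)-2-[(3R,6S)-6-{2-[(4aS,6R,8aS)-5,5-dimethyl-2,7-dimethylidenedecahydronaphthalen-6-yl]ethyl}-6-methyl-1,2-dioxan-3-yl]propanoate | C=C1CC[C@H]2[C@@H](C1)CC(=C)[C@@H](CC[C@@]1(C)CC[C@H]([C@@H](C)C(=O)OC)OO1)C2(C)C | intermediate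
24 | (2R)-2-[(3R,6S)-6-{2-[(4aS,6R,8aS)-5,5-dimethyl-2,7-dimethylidenedecahydronaphthalen-6-yl]ethyl}-6-methyl-1,2-dioxan-3-yl]propanoic acid | C=C1CC[C@H]2[C@@H](C1)CC(=C)[C@@H](CC[C@@]1(C)CC[C@H]([C@@H](C)C(=O)O)OO1)C2(C)C | target

**Step count and weak points**

Total step count: 13. Longest linear sequence: 11 steps (steps 1–3 and 6–13); steps 4–5 make the side-chain halide.

The three steps most likely to fail:

Step 9. The catalyst must override any bias from the existing C6 centre, and the hindered methyl ketone may add slowly. Slow addition would leave room for erosion at C4a, for aldol closure of the ring A ketone onto the side-chain ketone, or for the transannular aldol reaction known for cis-decalin-2,7-diones. The fallback sets out from thioester 15 and makes the Michael donor far more acidic. Claisen condensation of 15 with the lithium enolate of allyl acetate (LiN(i-Pr)2, THF, −78 °C) gives the allyl β-keto ester F1. Oxalic acid hydrolysis and the same amine-catalysed isomerisation follow, after which a trace of K2CO3 closes ring B through the β-keto ester to the bicyclic allyl keto ester F2. Pd(PPh3)4 and morpholine at room temperature then remove the allyl carboxylate with decarboxylation and return the route to 19.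

Step 11 (with the uncontrolled centre from step 10). The peroxide carbon is formed 1:1, and the Michael closure discriminates poorly between methyl and the CH2CH2 chain at that carbon. Compound 22 is therefore a minor component (roughly 10–20 % of the mixture) of a difficult separation. The fallback sets out from 19 and builds the peroxide by ionic, reagent-controlled steps. Asymmetric epoxidation of the chain trisubstituted alkene (KHSO5, fructose-derived ketone of the series that gives the 6S,7S isomer) gives the (6S,7S)-epoxide F3. Ethereal H2O2 with catalytic H3PMo12O40 opens it at the tertiary carbon with inversion to the hydroxy hydroperoxide F4. Et2NH in CF3CH2OH closes the ring to the hydroxy dioxane F5, in which the now branched, hydroxylated arm at the peroxide carbon prefers the equatorial position and so fixes the 3,6-relationship. 1,1′-Thiocarbonyldiimidazole gives the imidazolyl thiocarbonate F6, and Bu3SnH (high concentration, to outrun epoxide formation from the β-peroxy radical) with AIBN removes the extra oxygen and comes back to the route at 22.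

Step 12. The ylide is a strong base and nucleophile. It may epimerise C6 to the more stable epimer through the hindered C7 ketone, attack the O–O bond, or open the dioxane by enolising the ester. The fallback sets out from 19 and changes the order so that no peroxide is present during olefination. Double Wittig methylenation of 19 gives the bis-methylidene triene ester F7. The same asymmetric epoxidation, now selective for the trisubstituted chain alkene over the two 1,1-disubstituted ones, gives the epoxide F8. H2O2 with H3PMo12O40 gives the hydroxy hydroperoxide F9, and Et2NH in CF3CH2OH gives the hydroxy dioxane F10. Thiocarbonyldiimidazole gives the imidazolyl thiocarbonate F11, and Bu3SnH with AIBN returns the route at 23.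

Further compounds
F1 | step 9 | 1-(prop-2-en-1-yl) 12-methyl (4S,6E,10E)-4-[2-(4-methoxycyclohexa-1,4-dien-1-yl)propan-2-yl]-7,11-dimethyl-3-oxododeca-6,10-dienedioate | C=CCOC(=O)CC(=O)[C@@H](C/C=C(\C)CC/C=C(\C)C(=O)OC)C(C)(C)C1=CCC(OC)=CC1
F2 | step 9 | prop-2-en-1-yl ester of the C8-carboxylic acid of 19 (ring stereocentres as in 19, C8 as an epimer mixture) | O=C1CC[C@H]2[C@@H](C1)C(C(=O)OCC=C)C(=O)[C@@H](C/C=C(\C)CC/C=C(\C)C(=O)OC)C2(C)C
F3 | step 11 | methyl (2E)-8-[(4aS,6S,8aS)-5,5-dimethyl-2,7-dioxodecahydronaphthalen-6-yl]-6,7-epoxy-2,6-dimethyloct-2-enoate, (6S,7S)-epoxide | O=C1CC[C@H]2[C@@H](C1)CC(=O)[C@@H](C[C@@H]1O[C@@]1(C)CC/C=C(\C)C(=O)OC)C2(C)C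
F4 | step 11 | methyl (2E,6R,7S)-8-[(4aS,6S,8aS)-5,5-dimethyl-2,7-dioxodecahydronaphthalen-6-yl]-6-hydroperoxy-7-hydroxy-2,6-dimethyloct-2-enoate | O=C1CC[C@H]2[C@@H](C1)CC(=O)[C@@H](C[C@H](O)[C@@](OO)(C)CC/C=C(\C)C(=O)OC)C2(C)C
F5 | step 11 | methyl (2R)-2-[(3R,6R)-6-{(1S)-2-[(4aS,6S,8aS)-5,5-dimethyl-2,7-dioxodecahydronaphthalen-6-yl]-1-hydroxyethyl}-6-methyl-1,2-dioxan-3-yl]propanoate | O=C1CC[C@H]2[C@@H](C1)CC(=O)[C@@H](C[C@H](O)[C@@]1(C)CC[C@H]([C@@H](C)C(=O)OC)OO1)C2(C)C
F6 | step 11 | O-(imidazol-1-ylcarbonothioyl) derivative of F5 | O=C1CC[C@H]2[C@@H](C1)CC(=O)[C@@H](C[C@H](OC(=S)n1ccnc1)[C@@]1(C)CC[C@H]([C@@H](C)C(=O)OC)OO1)C2(C)C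
F7 | step 12 | methyl (2E,6E)-8-[(4aS,6R,8aS)-5,5-dimethyl-2,7-dimethylidenedecahydronaphthalen-6-yl]-2,6-dimethylocta-2,6-dienoate | C=C1CC[C@H]2[C@@H](C1)CC(=C)[C@@H](C/C=C(\C)CC/C=C(\C)C(=O)OC)C2(C)C
F8 | step 12 | (6S,7S)-6,7-epoxide of F7 at the chain trisubstituted alkene | C=C1CC[C@H]2[C@@H](C1)CC(=C)[C@@H](C[C@@H]1O[C@@]1(C)CC/C=C(\C)C(=O)OC)C2(C)C
F9 | step 12 | methyl (2E,6R,7S)-8-[(4aS,6R,8aS)-5,5-dimethyl-2,7-dimethylidenedecahydronaphthalen-6-yl]-6-hydroperoxy-7-hydroxy-2,6-dimethyloct-2-enoate | C=C1CC[C@H]2[C@@H](C1)CC(=C)[C@@H](C[C@H](O)[C@@](OO)(C)CC/C=C(\C)C(=O)OC)C2(C)C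
F10 | step 12 | methyl (2R)-2-[(3R,6R)-6-{(1S)-2-[(4aS,6R,8aS)-5,5-dimethyl-2,7-dimethylidenedecahydronaphthalen-6-yl]-1-hydroxyethyl}-6-methyl-1,2-dioxan-3-yl]propanoate | C=C1CC[C@H]2[C@@H](C1)CC(=C)[C@@H](C[C@H](O)[C@@]1(C)CC[C@H]([C@@H](C)C(=O)OC)OO1)C2(C)C
F11 | step 12 | O-(imidazol-1-ylcarbonothioyl) derivative of F10 | C=C1CC[C@H]2[C@@H](C1)CC(=C)[C@@H](C[C@H](OC(=S)n1ccnc1)[C@@]1(C)CC[C@H]([C@@H](C)C(=O)OC)OO1)C2(C)C
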